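**Retrosynthetic overview**

1. Desilylation and O‑prenylation at C7 lead back to a 5‑(arylethyl)‑2,2‑dimethyl‑2H‑chromen‑7‑ol. Its pyran ring is the only ring made in the route and is closed last (O1–C2), from an ortho‑(1‑hydroxy‑3‑methylbut‑2‑enyl)phenol through an o‑quinone methide and oxa‑6π closure.
2. Key disconnection: the C5–CH2 bond of the arylethyl chain is cut together with the neighbouring C4a–C4 bond. This gives a 3,5‑bis(methoxymethoxy)benzyne (triple bond C4a≡C5), a 2‑arylethyl Grignard reagent and 3‑methylbut‑2‑enal, joined in one pot.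
3. Enabling feature: on the benzo ring, C5 (arylethyl) and C4a (pyran carbon C4) are neighbours, and C8a, next to C4a, carries the ring oxygen O1. An O‑substituent on C8a polarises the C4a≡C5 aryne so that the carbanion enters at C5 and the electrophile at C4a. The second oxygen (C7) is meta to C5, so both oxygens can carry the same protecting group.
4. The aryne precursor, 1,2‑dibromo‑3,5‑bis(methoxymethoxy)benzene, comes from 5‑bromoresorcinol in two steps. The Grignard reagent comes from 4‑(2‑bromoethyl)phenol in two steps.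

Key step: step 5

Remark: the target is achiral. The only stereocentre formed on the way (the carbinol carbon of 11) is racemic and becomes sp2 in step 6. Ring positions are given in 2H‑chromene numbering. Compound 11 is acid‑labile and should be filtered quickly through Et3N‑deactivated silica or used crude.

**Route**

Step 1
Reactants: 1 5‑bromobenzene‑1,3‑diol
Product: 2 1‑bromo‑3,5‑bis(methoxymethoxy)benzene
Conditions: MOMCl (2.5 equiv), i‑Pr2NEt, CH2Cl2, 0 °C → rt
Reagents that add atoms: chloromethyl methyl ether (MOMCl), COCCl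
Why: Williamson‑type O‑alkylation of both phenols gives base‑stable, acid‑labile MOM acetals that later act as inductive and chelating directors for the aryne.

Step 2
Reactants: 2 1‑bromo‑3,5‑bis(methoxymethoxy)benzene
Product: 3 1,2‑dibromo‑3,5‑bis(methoxymethoxy)benzene
Conditions: NBS (1.0 equiv), MeCN, 0 °C → rt, dark
Reagents that add atoms: N‑bromosuccinimide, O=C1CCC(=O)N1Br
Why: Electrophilic aromatic bromination should occur para to one MOM ether and ortho to the other (next to the bromide), because the site between the two MOM ethers is the more hindered one, as is usual for 5‑substituted resorcinol diethers.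

Step 3
Reactants: 4 4‑(2‑bromoethyl)phenol
Product: 5 [4‑(2‑bromoethyl)phenoxy]tri(propan‑2‑yl)silane
Conditions: TIPSOTf, 2,6‑lutidine, CH2Cl2, 0 °C
Reagents that add atoms: triisopropylsilyl trifluoromethanesulfonate, CC(C)[Si](OS(=O)(=O)C(F)(F)F)(C(C)C)C(C)C
Why: O‑silylation of the phenol with a hindered silyl triflate and a non‑nucleophilic base leaves the primary bromide untouched and gives an aryl silyl ether that tolerates Grignard, dilute acid and carbonate conditions.

Step 4
Reactants: 5 [4‑(2‑bromoethyl)phenoxy]tri(propan‑2‑yl)silane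
Product: 6 {2‑[4‑(triisopropylsilyloxy)phenyl]ethyl}magnesium bromide (titrated THF solution, used directly)
Conditions: Mg turnings (I2 cat.), THF, slow addition, 25–40 °C
Reagents that add atoms: magnesium, [Mg]
Why: Grignard formation by oxidative insertion of magnesium into the primary C–Br bond, with slow addition to suppress Wurtz coupling; the aryl silyl ether is inert.

Step 5
Reactants: 3 1,2‑dibromo‑3,5‑bis(methoxymethoxy)benzene; 6 {2‑[4‑(triisopropylsilyloxy)phenyl]ethyl}magnesium bromide; 7 3‑methylbut‑2‑enal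
Product: 11 1‑[2,4‑bis(methoxymethoxy)‑6‑{2‑[4‑(triisopropylsilyloxy)phenyl]ethyl}phenyl]‑3‑methylbut‑2‑en‑1‑ol (racemic), via bromoarylmagnesium chloride 8 (not isolated), via aryne 9 (not isolated), via arylmagnesium bromide 10 (not isolated)
Conditions: 3, i‑PrMgCl·LiCl (1.05 equiv), THF, −15 °C; then 6 (2.5 equiv), −15 → 60 °C; then 7 (4 equiv), −40 → 0 °C; aq NH4Cl
Reagents that add atoms: 3‑methylbut‑2‑enal (7), CC(C)=CC=O
Why: Bromine–magnesium exchange at the C–Br bond flanked by the MOM ether gives 8, which on warming loses MgBrCl to the aryne 9; the alkyl Grignard 6 then adds across the strained triple bond (carbomagnesiation), making the aryl–CH2 bond and leaving magnesium on the neighbouring carbon (10), which is finally quenched by 1,2‑addition to the enal 7. The closest known reaction type is the carbomagnesiation of arynes and pyridynes generated from ortho‑haloarylmagnesium species with alkyl or aryl Grignard reagents followed by electrophile trapping, together with the long‑known addition of alkyllithiums to 3‑alkoxybenzynes. No ring is closed in this step. The carbinol centre is formed without control (racemate) and becomes sp2 in step 6, so no stereocontrol element is needed. The selectivity needed is regiochemical: the nucleophile must enter at the aryne carbon remote from the adjacent MOM ether, which the σ‑withdrawing oxygen secures by distorting the aryne towards attack at the distal carbon and by stabilising and chelating the carbanion that develops at the proximal carbon, while the second MOM ether (meta to the attacked carbon) has only a weak opposing influence. Complete exchange before warming and an excess of 6 should keep 8 from adding to the aryne, and the β,β‑disubstituted enal should take the arylmagnesium at the carbonyl carbon.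

Step 6
Reactants: 11 1‑[2,4‑bis(methoxymethoxy)‑6‑{2‑[4‑(triisopropylsilyloxy)phenyl]ethyl}phenyl]‑3‑methylbut‑2‑en‑1‑ol
Product: 13 2,2‑dimethyl‑5‑{2‑[4‑(triisopropylsilyloxy)phenyl]ethyl}‑2H‑chromen‑7‑ol, via o‑quinone methide 12 (not isolated)
Conditions: conc. HCl (cat.), MeOH/THF, 0 → 40 °C; NaHCO3 quench
Reagents that add atoms: none
Why: Acidic methanolysis cleaves both MOM acetals while the doubly activated benzylic‑allylic alcohol ionises, and loss of water gives the vinyl o‑quinone methide 12 (in acid its O‑protonated form, the allyl cation), which closes by oxa‑6π electrocyclisation through the only ortho oxygen to the 2,2‑dimethyl‑2H‑chromene, leaving the para phenol free and the aryl TIPS ether intact.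

Step 7
Reactants: 13 2,2‑dimethyl‑5‑{2‑[4‑(triisopropylsilyloxy)phenyl]ethyl}‑2H‑chromen‑7‑ol; 14 1‑bromo‑3‑methylbut‑2‑ene
Product: 15 (4‑{2‑[2,2‑dimethyl‑7‑(3‑methylbut‑2‑en‑1‑yloxy)‑2H‑chromen‑5‑yl]ethyl}phenoxy)tri(propan‑2‑yl)silane
Conditions: K2CO3, acetone, 45 °C
Reagents that add atoms: 1‑bromo‑3‑methylbut‑2‑ene (14), CC(C)=CCBr
Why: Williamson ether synthesis on the only free phenol with a primary allylic bromide under mild carbonate conditions should give O‑ rather than C‑alkylation and is tolerated by the chromene and the aryl TIPS ether.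

Step 8
Reactants: 15 (4‑{2‑[2,2‑dimethyl‑7‑(3‑methylbut‑2‑en‑1‑yloxy)‑2H‑chromen‑5‑yl]ethyl}phenoxy)tri(propan‑2‑yl)silane
Product: 16 4‑{2‑[2,2‑dimethyl‑7‑(3‑methylbut‑2‑en‑1‑yloxy)‑2H‑chromen‑5‑yl]ethyl}phenol (CNP0337021.0)
Conditions: TBAF (1.1 equiv), AcOH (1.1 equiv), THF, 0 °C
Reagents that add atoms: none
Why: Fluoride‑mediated cleavage of the aryl silyl ether (driven by Si–F bond formation, buffered with acetic acid) should free the phenol without touching the prenyl ether or the chromene.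

**Compound list**

1 | 5‑bromobenzene‑1,3‑diol (5‑bromoresorcinol) | Oc1cc(O)cc(Br)c1 | starting material
2 | 1‑bromo‑3,5‑bis(methoxymethoxy)benzene | COCOc1cc(OCOC)cc(Br)c1 | intermediate
3 | 1,2‑dibromo‑3,5‑bis(methoxymethoxy)benzene | COCOc1cc(OCOC)c(Br)c(Br)c1 | intermediate
4 | 4‑(2‑bromoethyl)phenol | Oc1ccc(CCBr)cc1 | starting material
5 | [4‑(2‑bromoethyl)phenoxy]tri(propan‑2‑yl)silane | CC(C)[Si](Oc1ccc(CCBr)cc1)(C(C)C)C(C)C | intermediate
6 | {2‑[4‑(triisopropylsilyloxy)phenyl]ethyl}magnesium bromide | CC(C)[Si](Oc1ccc(CC[Mg]Br)cc1)(C(C)C)C(C)C | intermediate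
7 | 3‑methylbut‑2‑enal | CC(C)=CC=O | starting material
8 | [2‑bromo‑4,6‑bis(methoxymethoxy)phenyl]magnesium chloride (LiCl complex) | COCOc1cc(Br)c([Mg]Cl)c(OCOC)c1 | intermediate
9 | 3,5‑bis(methoxymethoxy)benzyne (1,2‑didehydro‑3,5‑bis(methoxymethoxy)benzene) | COCOC1=CC#CC(OCOC)=C1 | intermediate
10 | [2,4‑bis(methoxymethoxy)‑6‑{2‑[4‑(triisopropylsilyloxy)phenyl]ethyl}phenyl]magnesium bromide | COCOc1cc(CCc2ccc(O[Si](C(C)C)(C(C)C)C(C)C)cc2)c([Mg]Br)c(OCOC)c1 | intermediate
11 | 1‑[2,4‑bis(methoxymethoxy)‑6‑{2‑[4‑(triisopropylsilyloxy)phenyl]ethyl}phenyl]‑3‑methylbut‑2‑en‑1‑ol (racemic) | COCOc1cc(CCc2ccc(O[Si](C(C)C)(C(C)C)C(C)C)cc2)c(C(O)C=C(C)C)c(OCOC)c1 | intermediate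
12 | 3‑hydroxy‑6‑(3‑methylbut‑2‑en‑1‑ylidene)‑5‑{2‑[4‑(triisopropylsilyloxy)phenyl]ethyl}cyclohexa‑2,4‑dien‑1‑one (o‑quinone methide, exocyclic alkene geometry not fixed) | CC(C)=CC=C1C(=O)C=C(O)C=C1CCc1ccc(O[Si](C(C)C)(C(C)C)C(C)C)cc1 | intermediate
13 | 2,2‑dimethyl‑5‑{2‑[4‑(triisopropylsilyloxy)phenyl]ethyl}‑2H‑chromen‑7‑ol | CC1(C)C=Cc2c(CCc3ccc(O[Si](C(C)C)(C(C)C)C(C)C)cc3)cc(O)cc2O1 | intermediate
14 | 1‑bromo‑3‑methylbut‑2‑ene (prenyl bromide) | CC(C)=CCBr | starting material
15 | (4‑{2‑[2,2‑dimethyl‑7‑(3‑methylbut‑2‑en‑1‑yloxy)‑2H‑chromen‑5‑yl]ethyl}phenoxy)tri(propan‑2‑yl)silane | CC(C)=CCOc1cc(CCc2ccc(O[Si](C(C)C)(C(C)C)C(C)C)cc2)c2c(c1)OC(C)(C)C=C2 | intermediate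
16 | 4‑{2‑[2,2‑dimethyl‑7‑(3‑methylbut‑2‑en‑1‑yloxy)‑2H‑chromen‑5‑yl]ethyl}phenol | CC(C)=CCOc1cc(CCc2ccc(O)cc2)c2c(c1)OC(C)(C)C=C2 | target

**Step count**

Total steps: 8. Longest linear sequence: 6 (steps 1, 2, 5, 6, 7, 8; the branch 3, 4, 5, 6, 7, 8 is equally long).

**Steps most likely to fail**

Step 5. Aryne generation from 8 may be slow or incomplete, 8 may add to the aryne in place of 6 (oligomerisation), or the hindered arylmagnesium 10 may deprotonate the enal at the γ‑position instead of adding to the carbonyl. The fallback builds the same two bonds stepwise with known chemistry. It sets out from 3: bromine–magnesium exchange at the bromide flanked by the MOM ether (i‑PrMgCl·LiCl, THF, −15 °C) and trapping with 7 at −40 °C, without warming, should give 1‑[2‑bromo‑4,6‑bis(methoxymethoxy)phenyl]‑3‑methylbut‑2‑en‑1‑ol F1. Acid treatment as in step 6 should then give 5‑bromo‑2,2‑dimethyl‑2H‑chromen‑7‑ol F2. Grignard reagent 6 is transmetalated with ZnCl2 to {2‑[4‑(triisopropylsilyloxy)phenyl]ethyl}zinc chloride F3. A Negishi coupling of F3 with F2 (phenol deprotonated beforehand with NaH; Pd(OAc)2/SPhos, THF, 50 °C) forms the same aryl–CH2 bond and comes back to the route at 13.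

Step 6. The electron‑rich chromene may oligomerise or add methanol at its double bond under the acid needed for the slower para MOM cleavage, and cationic intermediates may be diverted to methyl ethers or dienes. The fallback separates MOM cleavage from chromene formation by a change of oxidation level. It sets out from 11: MnO2 in CH2Cl2 should give the enone 1‑[2,4‑bis(methoxymethoxy)‑6‑{2‑[4‑(triisopropylsilyloxy)phenyl]ethyl}phenyl]‑3‑methylbut‑2‑en‑1‑one F4. HCl/MeOH then removes both MOM groups on the now acyl‑deactivated ring, and the ortho phenol closes by oxa‑Michael addition to 7‑hydroxy‑2,2‑dimethyl‑5‑{2‑[4‑(triisopropylsilyloxy)phenyl]ethyl}chroman‑4‑one F5. Prenylation with 14 and K2CO3 in acetone gives 2,2‑dimethyl‑7‑(3‑methylbut‑2‑en‑1‑yloxy)‑5‑{2‑[4‑(triisopropylsilyloxy)phenyl]ethyl}chroman‑4‑one F6. NaBH4 reduction gives the racemic 2,2‑dimethyl‑7‑(3‑methylbut‑2‑en‑1‑yloxy)‑5‑{2‑[4‑(triisopropylsilyloxy)phenyl]ethyl}chroman‑4‑ol F7. Non‑acidic dehydration (MsCl, Et3N, CH2Cl2, 0 °C → rt) comes back to the route at 15.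

Step 4. Wurtz homocoupling of the 2‑arylethyl bromide and incomplete magnesium insertion may give a reagent of poor titre that spoils the stoichiometry of step 5. The fallback replaces oxidative insertion by halogen–lithium exchange. It sets out from 5: a Finkelstein reaction (NaI, acetone) should give [4‑(2‑iodoethyl)phenoxy]tri(propan‑2‑yl)silane F8. Iodine–lithium exchange (t‑BuLi, 2 equiv, Et2O/pentane, −78 °C) gives {2‑[4‑(triisopropylsilyloxy)phenyl]ethyl}lithium F9. Transmetalation with MgBr2·OEt2 comes back to the route at 6.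

**Further compounds**

F1 | step 5 | 1‑[2‑bromo‑4,6‑bis(methoxymethoxy)phenyl]‑3‑methylbut‑2‑en‑1‑ol (racemic) | COCOc1cc(Br)c(C(O)C=C(C)C)c(OCOC)c1
F2 | step 5 | 5‑bromo‑2,2‑dimethyl‑2H‑chromen‑7‑ol | CC1(C)C=Cc2c(Br)cc(O)cc2O1
F3 | step 5 | {2‑[4‑(triisopropylsilyloxy)phenyl]ethyl}zinc chloride | CC(C)[Si](Oc1ccc(CC[Zn]Cl)cc1)(C(C)C)C(C)C
F4 | step 6 | 1‑[2,4‑bis(methoxymethoxy)‑6‑{2‑[4‑(triisopropylsilyloxy)phenyl]ethyl}phenyl]‑3‑methylbut‑2‑en‑1‑one | COCOc1cc(CCc2ccc(O[Si](C(C)C)(C(C)C)C(C)C)cc2)c(C(=O)C=C(C)C)c(OCOC)c1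
F5 | step 6 | 7‑hydroxy‑2,2‑dimethyl‑5‑{2‑[4‑(triisopropylsilyloxy)phenyl]ethyl}chroman‑4‑one | CC1(C)CC(=O)c2c(CCc3ccc(O[Si](C(C)C)(C(C)C)C(C)C)cc3)cc(O)cc2O1
F6 | step 6 | 2,2‑dimethyl‑7‑(3‑methylbut‑2‑en‑1‑yloxy)‑5‑{2‑[4‑(triisopropylsilyloxy)phenyl]ethyl}chroman‑4‑one | CC(C)=CCOc1cc(CCc2ccc(O[Si](C(C)C)(C(C)C)C(C)C)cc2)c2c(c1)OC(C)(C)CC2=O
F7 | step 6 | 2,2‑dimethyl‑7‑(3‑methylbut‑2‑en‑1‑yloxy)‑5‑{2‑[4‑(triisopropylsilyloxy)phenyl]ethyl}chroman‑4‑ol (racemic) | CC(C)=CCOc1cc(CCc2ccc(O[Si](C(C)C)(C(C)C)C(C)C)cc2)c2c(c1)OC(C)(C)CC2O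
F8 | step 4 | [4‑(2‑iodoethyl)phenoxy]tri(propan‑2‑yl)silane | CC(C)[Si](Oc1ccc(CCI)cc1)(C(C)C)C(C)C
F9 | step 4 | {2‑[4‑(triisopropylsilyloxy)phenyl]ethyl}lithium | CC(C)[Si](Oc1ccc(CC[Li])cc1)(C(C)C)C(C)C
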